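**Retrosynthetic overview**
1. 19 <= 18 <= 17. Acetylation of the only free (primary) OH and one global hydrogenolysis (two ArO-Bn groups, one BOM group) come last.
2. 17 <= 14 (key step). The oxolane ring (O1, C2, C3, C4, C5) is made by contracting an oxan-4-one ring. In that ring the future CH2OAc carbon (C9) is still a ring member, the carbonyl carbon between oxolane C3 and C4. Hydride addition, a 1,2-shift of C4 from C9 to C3 with loss of mesylate, and reduction of the expelled formyl group follow in one operation.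
3. Enabling feature. Oxolane C3 carries a one-carbon branch and sits next to the fully substituted carbinol carbon C4, giving the aldol-type array C9-C3-C4-O. With C9 in the ring as C=O, both neighbours are alpha-carbons. C4 has no H, so enolisation, leaving group and shift are each confined to one site. In the chair fixed by the equatorial aryl and benzyl groups, the equatorial C3-OMs bond is antiperiplanar to the C9-C4 ring bond.
4. 14 <= 8 by two alpha-hydroxylations. 8 <= 4 by iodination and Negishi benzylation. 4 <= 1 + 2 by a catalytic asymmetric hetero-Diels-Alder reaction, the only external source of chirality.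
5. Ring order. Both arenes are bought, the six-membered O-ring is formed in step 1, and it is contracted to the five-membered O-ring in step 8.

Key step: step 8

Assumption: (S)-BINOL/Ti(OiPr)4 is taken to direct the diene to the Si face of aldehyde 1, the sense it shows with other pi-nucleophiles and aromatic aldehydes. If the sense is opposite, (R)-BINOL is used and nothing else changes.
Numbering used: oxanone O1, C2 (aryl), C3, C4 (C=O), C5 (quaternary), C6. Oxolane O1, C2 (aryl), C3 (CH2O branch), C4 (quaternary), C5. Ar = 4-(benzyloxy)-3-methoxyphenyl.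

Step 1
Reactants: 1 4-(benzyloxy)-3-methoxybenzaldehyde; 2 Danishefsky's diene, (E)-1-methoxy-3-(trimethylsilyloxy)buta-1,3-diene
Product: 4 (2S)-2-[4-(benzyloxy)-3-methoxyphenyl]-2,3-dihydro-4H-pyran-4-one, via silylated aldol adduct 3 (not isolated)
Conditions: (S)-BINOL (20 mol %), Ti(OiPr)4 (10 mol %), 4 Å MS, Et2O, -20 °C; then CF3CO2H (cat.), CH2Cl2, 0 °C; aqueous work-up
Reagents that add atoms: none
Why: This is the catalytic asymmetric hetero-Diels-Alder reaction in its Mukaiyama aldol/cyclisation variant, in which C-C bond formation on the Si face of 1 sets C2 as S and acid then closes the ring by oxa-Michael addition with loss of methanol.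

Step 2
Reactants: 4 (2S)-2-aryl-2,3-dihydro-4H-pyran-4-one
Product: 5 (2S)-2-[4-(benzyloxy)-3-methoxyphenyl]-5-iodo-2,3-dihydro-4H-pyran-4-one
Conditions: I2 (2 equiv), pyridine-CH2Cl2 (1:1), 0 °C to rt
Reagents that add atoms: iodine, II
Why: This is electrophilic alpha-iodination of a vinylogous ester, in which C5 is the only nucleophilic enone carbon and I2/pyridine is too mild to iodinate the dialkoxyarene.

Step 3
Reactants: 5 (2S)-5-iodo-dihydropyranone; 6 4-(benzyloxy)-3-methoxybenzyl chloride
Product: 8 (2S)-5-[4-(benzyloxy)-3-methoxybenzyl]-2-[4-(benzyloxy)-3-methoxyphenyl]-2,3-dihydro-4H-pyran-4-one, via benzylzinc chloride 7 (not isolated)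
Conditions: 6, Zn dust (1.5 equiv), LiCl (1.5 equiv), THF, 25 °C; then 5, Pd(OAc)2 (2 mol %), SPhos (4 mol %), THF, 25 °C
Reagents that add atoms: none
Why: This is a Negishi cross-coupling of an alpha-iodoenone with a benzylic zinc chloride from LiCl-assisted zinc insertion, which avoids Wurtz coupling of the electron-rich benzyl halide and leaves C2 untouched.

Step 4
Reactants: 8 (2S)-5-benzyl-dihydropyranone
Product: 10 (2S,5R)-5-[4-(benzyloxy)-3-methoxybenzyl]-2-[4-(benzyloxy)-3-methoxyphenyl]-5-hydroxyoxan-4-one (OH cis to aryl; aryl and benzyl equatorial, OH axial), via lithium enolate 9 (not isolated)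
Conditions: LiBH(s-Bu)3 (L-Selectride, 1.1 equiv), THF, -78 °C; then 2-(phenylsulfonyl)-3-phenyloxaziridine (1.5 equiv), -78 °C; AcOH quench
Reagents that add atoms: 2-(phenylsulfonyl)-3-phenyloxaziridine, O=S(=O)(c1ccccc1)N1OC1c1ccccc1
Why: 1,4-Hydride addition to the dihydropyranone gives only the C4=C5 enolate, and Davis oxidation by stereoelectronically preferred axial attack on the half-chair with pseudo-equatorial aryl places oxygen cis to the aryl group (5R) and leaves the benzyl group equatorial.

Step 5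
Reactants: 10 (2S,5R)-5-hydroxyoxan-4-one
Product: 11 (2S,5R)-5-[4-(benzyloxy)-3-methoxybenzyl]-2-[4-(benzyloxy)-3-methoxyphenyl]-5-[(benzyloxy)methoxy]oxan-4-one
Conditions: BOMCl (3 equiv), i-Pr2NEt (4 equiv), Bu4NI (10 mol %), ClCH2CH2Cl, 50 °C
Reagents that add atoms: benzyl chloromethyl ether, ClCOCc1ccccc1
Why: This is O-alkylation of a hindered tertiary alcohol with a reactive chloromethyl ether under amine base, and the BOM group cannot migrate, blocks a second oxyanion in step 8 and falls off in the final hydrogenolysis.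

Step 6
Reactants: 11 (2S,5R)-5-BOM-oxy-oxan-4-one
Product: 13 (2R,3R,5R)-5-[4-(benzyloxy)-3-methoxybenzyl]-2-[4-(benzyloxy)-3-methoxyphenyl]-5-[(benzyloxy)methoxy]-3-hydroxyoxan-4-one (3-OH equatorial, trans to aryl), via sodium enolate 12 (not isolated)
Conditions: NaN(SiMe3)2 (1.2 equiv), THF, -78 °C; then 2-(phenylsulfonyl)-3-phenyloxaziridine (1.5 equiv), -78 °C; AcOH quench at -78 °C
Reagents that add atoms: 2-(phenylsulfonyl)-3-phenyloxaziridine, O=S(=O)(c1ccccc1)N1OC1c1ccccc1
Why: In this Davis enolate hydroxylation C5 has no H so only the C3 enolate can form, and the oxaziridine should approach the face opposite to the axial OBOM and the C2 aryl group to give the equatorial 3-OH (3R), which is also the more stable epimer.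

Step 7
Reactants: 13 (2R,3R,5R)-3-hydroxyoxan-4-one
Product: 14 (2R,3R,5R)-5-[4-(benzyloxy)-3-methoxybenzyl]-2-[4-(benzyloxy)-3-methoxyphenyl]-5-[(benzyloxy)methoxy]-4-oxooxan-3-yl methanesulfonate
Conditions: MsCl (1.5 equiv), pyridine, CH2Cl2, 0 °C
Reagents that add atoms: methanesulfonyl chloride, CS(=O)(=O)Cl
Why: This is sulfonylation of the only free hydroxyl with retention at C3, and pyridine is too weak a base to enolise the alpha-mesyloxy ketone.

Step 8
Reactants: 14 (2R,3R,5R)-4-oxooxan-3-yl methanesulfonate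
Product: 17 {(2S,3R,4S)-4-[4-(benzyloxy)-3-methoxybenzyl]-2-[4-(benzyloxy)-3-methoxyphenyl]-4-[(benzyloxy)methoxy]oxolan-3-yl}methanol, via lithium alkoxide 15 (not isolated), via oxolane-3-carbaldehyde 16 (not isolated)
Conditions: LiEt3BH (4 equiv), THF, -78 °C to 25 °C (50 °C to completion); H2O work-up
Reagents that add atoms: none
Why: LiEt3BH adds to the C4 carbonyl from the open axial face, opposite to the axial OBOM, to give alkoxide 15; in its chair, locked by the equatorial C2 aryl and C5 benzyl groups, the equatorial C3-OMs bond is antiperiplanar to the C4-C5 ring bond, so the oxyanion drives a semipinacol 1,2-shift of C5 from C4 to C3, mesylate leaves, and the formyl group of 16 is reduced at once by excess hydride. The closest known reaction types are the LiEt3BH-induced contraction of pyranoside vicinal hydroxy sulfonates to hydroxymethyl-branched furanosides and the reductive pinacol-type rearrangement of alpha-mesyloxy ketones. The oxolane ring is closed by this suprafacial 1,2-alkyl shift, an intramolecular backside (3-exo-tet-like) displacement at C3 by the C4-C5 sigma bond, which turns the six-membered ring into the five-membered one and forges the hindered bond to the fully substituted carbinol carbon. The one new stereocentre that survives, oxolane C3, is fixed by inversion at the mesylate carbon (3R, CH2OH trans to aryl and cis to benzyl); the migrating carbon keeps its configuration, C2 is untouched, and the carbinol centre of 15 vanishes, so its configuration does not matter. The carbon shift must win over epoxide closure, shift of the ring oxygen, hydride shift and direct displacement: epoxide closure would need a twist-boat and the face crowded by aryl and OBOM, no C-H bond is antiperiplanar to the leaving group, external hydride cannot reach the rear of an equatorial sulfonate, and only the carbon shift is accelerated by the oxyanion. The BOM ether keeps the tertiary oxygen from becoming a second oxyanion (no Grob or retro-aldol cleavage), and the fast reduction of 16 forestalls epimerisation and beta-elimination.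

Step 9
Reactants: 17 oxolan-3-ylmethanol
Product: 18 {(2S,3R,4S)-4-[4-(benzyloxy)-3-methoxybenzyl]-2-[4-(benzyloxy)-3-methoxyphenyl]-4-[(benzyloxy)methoxy]oxolan-3-yl}methyl acetate
Conditions: Ac2O (1.5 equiv), pyridine, DMAP (5 mol %), CH2Cl2, 0 °C to rt
Reagents that add atoms: acetic anhydride, CC(=O)OC(C)=O
Why: This is nucleophile-catalysed acetylation of the only free, primary hydroxyl group.

Step 10
Reactants: 18 protected acetate
Product: 19 olivil monoacetate, {(2S,3R,4S)-4-hydroxy-4-(4-hydroxy-3-methoxybenzyl)-2-(4-hydroxy-3-methoxyphenyl)oxolan-3-yl}methyl acetate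
Conditions: H2 (1 atm), 10% Pd/C, EtOAc-EtOH, rt, stopped at full debenzylation
Reagents that add atoms: none
Why: Hydrogenolysis removes the two aryl benzyl ethers and the BOM benzyl group (the resulting hemiacetal loses formaldehyde), and neutral solvent, 1 atm and short exposure should spare the cyclic benzylic C2-O1 bond and the acetate.

**Compound list**
1 | 4-(benzyloxy)-3-methoxybenzaldehyde | O=Cc1ccc(OCc2ccccc2)c(OC)c1 | starting material
2 | Danishefsky's diene | CO/C=C/C(=C)O[Si](C)(C)C | starting material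
3 | (1E,5S)-5-Ar-1-methoxy-5-(trimethylsilyloxy)pent-1-en-3-one | CO/C=C/C(=O)C[C@H](O[Si](C)(C)C)c1ccc(OCc2ccccc2)c(OC)c1 | intermediate
4 | (2S)-2-Ar-2,3-dihydro-4H-pyran-4-one | O=C1C=CO[C@H](c2ccc(OCc3ccccc3)c(OC)c2)C1 | intermediate
5 | (2S)-2-Ar-5-iodo-2,3-dihydro-4H-pyran-4-one | O=C1C(I)=CO[C@H](c2ccc(OCc3ccccc3)c(OC)c2)C1 | intermediate
6 | 4-(benzyloxy)-3-methoxybenzyl chloride | ClCc1ccc(OCc2ccccc2)c(OC)c1 | starting material
7 | [4-(benzyloxy)-3-methoxybenzyl]zinc chloride | Cl[Zn]Cc1ccc(OCc2ccccc2)c(OC)c1 | intermediate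
8 | (2S)-2-Ar-5-(ArCH2)-2,3-dihydro-4H-pyran-4-one | O=C1C(Cc2ccc(OCc3ccccc3)c(OC)c2)=CO[C@H](c2ccc(OCc3ccccc3)c(OC)c2)C1 | intermediate
9 | lithium C4=C5 enolate of (2S)-2-Ar-5-(ArCH2)oxan-4-one | [Li+].[O-]C1=C(Cc2ccc(OCc3ccccc3)c(OC)c2)CO[C@H](c2ccc(OCc3ccccc3)c(OC)c2)C1 | intermediate
10 | (2S,5R)-2-Ar-5-(ArCH2)-5-hydroxyoxan-4-one | O=C1[C@@](O)(Cc2ccc(OCc3ccccc3)c(OC)c2)CO[C@H](c2ccc(OCc3ccccc3)c(OC)c2)C1 | intermediate
11 | (2S,5R)-2-Ar-5-(ArCH2)-5-[(benzyloxy)methoxy]oxan-4-one | O=C1[C@@](OCOCc2ccccc2)(Cc2ccc(OCc3ccccc3)c(OC)c2)CO[C@H](c2ccc(OCc3ccccc3)c(OC)c2)C1 | intermediate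
12 | sodium C3=C4 enolate of 11 (2S,5R) | [Na+].[O-]C1=C[C@@H](c2ccc(OCc3ccccc3)c(OC)c2)OC[C@]1(OCOCc2ccccc2)Cc2ccc(OCc3ccccc3)c(OC)c2 | intermediate
13 | (2R,3R,5R)-3-hydroxy derivative of 11 | O=C1[C@H](O)[C@@H](c2ccc(OCc3ccccc3)c(OC)c2)OC[C@]1(OCOCc2ccccc2)Cc2ccc(OCc3ccccc3)c(OC)c2 | intermediate
14 | (2R,3R,5R)-4-oxooxan-3-yl methanesulfonate | O=C1[C@H](OS(C)(=O)=O)[C@@H](c2ccc(OCc3ccccc3)c(OC)c2)OC[C@]1(OCOCc2ccccc2)Cc2ccc(OCc3ccccc3)c(OC)c2 | intermediate
15 | lithium (2R,3S,4S,5R)-3-(mesyloxy)oxan-4-olate (4-O equatorial) | [Li+].[O-][C@H]1[C@H](OS(C)(=O)=O)[C@@H](c2ccc(OCc3ccccc3)c(OC)c2)OC[C@]1(OCOCc2ccccc2)Cc2ccc(OCc3ccccc3)c(OC)c2 | intermediate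
16 | (2S,3R,4S)-2-Ar-4-(ArCH2)-4-[(benzyloxy)methoxy]oxolane-3-carbaldehyde | O=C[C@@H]1[C@@H](c2ccc(OCc3ccccc3)c(OC)c2)OC[C@]1(OCOCc2ccccc2)Cc2ccc(OCc3ccccc3)c(OC)c2 | intermediate
17 | {(2S,3R,4S)-2-Ar-4-(ArCH2)-4-[(benzyloxy)methoxy]oxolan-3-yl}methanol | OC[C@@H]1[C@@H](c2ccc(OCc3ccccc3)c(OC)c2)OC[C@]1(OCOCc2ccccc2)Cc2ccc(OCc3ccccc3)c(OC)c2 | intermediate
18 | acetate of 17 (2S,3R,4S) | CC(=O)OC[C@@H]1[C@@H](c2ccc(OCc3ccccc3)c(OC)c2)OC[C@]1(OCOCc2ccccc2)Cc2ccc(OCc3ccccc3)c(OC)c2 | intermediate
19 | olivil monoacetate (2S,3R,4S) | COc1cc(C[C@@]2(O)CO[C@H](c3ccc(O)c(OC)c3)[C@H]2COC(C)=O)ccc1O | target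

Total step count: 10. Longest linear sequence: 10 steps (1 to 19).

**Steps most likely to fail**

1. Step 8.
 - What may go wrong: the alkoxide may close to an epoxide through a twist-boat and then be opened by hydride. The ring oxygen may shift instead of carbon. Hydride may also attack sulfur and merely strip the mesyl group.
 - Fallback: it sets out from 11 and comes back at 17, and it contracts the same ring without any leaving-group geometry.
 - Trifluoroacetylation of the C3 enolate (LiN(SiMe3)2, CF3CO2CH2CF3, -78 °C) would give the 3-(trifluoroacetyl) ketone F1.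
 - Detrifluoroacetylative diazo transfer (MsN3, Et3N, H2O, MeCN) would give the alpha-diazo ketone F2.
 - Irradiation in methanol (photochemical Wolff rearrangement, with C5 again the migrating carbon) would give the methyl oxolane-3-carboxylate F3.
 - The C3 centre of F3 is brought to the 2,3-trans arrangement by NaOMe equilibration, because the other epimer holds the ester cis to both aryl and OBOM.
 - LiAlH4 reduction then gives 17.

2. Step 4.
 - What may go wrong: facial selectivity of oxygen transfer may be poor through attack on the half-chair with pseudo-axial aryl. The hindered enolate may be captured by the sulfonimine left by the oxaziridine. The ring alkoxide may be lost from C6 before oxidation.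
 - Fallback: it sets out from 8 and comes back at 10, and it replaces enolate chemistry with a radical hydrofunctionalisation.
 - A Mukaiyama-type reductive oxygenation (Mn(dpm)3 cat., PhSiH3, O2, i-PrOH, 0 °C) transfers an H atom to C6.
 - The tertiary alpha-keto radical at C5 is trapped by O2 to give the tertiary hydroperoxide F4.
 - P(OEt)3 reduces F4 to 10.

3. Step 6.
 - What may go wrong: enolate 12 may open by retro-oxa-Michael loss of the ring alkoxide from the benzylic carbon. The oxidant may attack the wrong face and give the axial 3-OH.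
 - Fallback: it sets out from 11 and comes back at 13, and it makes use of the ring opening.
 - KN(SiMe3)2 (-78 to 0 °C) followed by Et3SiCl would give the ring-opened silyloxy enone F5.
 - Juliá-Colonna epoxidation (poly-L-leucine, urea-H2O2, DBU, THF) under reagent control would give the trans-epoxy ketone F6.
 - HF·pyridine releases the hydroxy epoxy ketone F7.
 - Under mild acid (PPTS, CH2Cl2) the primary OH of F7 opens the epoxide at the benzylic carbon (6-endo, inversion). This is the aliphatic counterpart of the chalcone epoxide to dihydroflavonol cyclisation and gives 13.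

**Further compounds**
F1 | step 8 | (2S,5R)-2-Ar-5-(ArCH2)-5-[(benzyloxy)methoxy]-3-(trifluoroacetyl)oxan-4-one (C3 enolisable, not defined) | O=C1C(C(=O)C(F)(F)F)[C@@H](c2ccc(OCc3ccccc3)c(OC)c2)OC[C@]1(OCOCc2ccccc2)Cc2ccc(OCc3ccccc3)c(OC)c2
F2 | step 8 | (2R,5R)-3-diazo-2-Ar-5-(ArCH2)-5-[(benzyloxy)methoxy]oxan-4-one | O=C1C(=[N+]=[N-])[C@@H](c2ccc(OCc3ccccc3)c(OC)c2)OC[C@]1(OCOCc2ccccc2)Cc2ccc(OCc3ccccc3)c(OC)c2
F3 | step 8 | methyl (2S,3R,4S)-2-Ar-4-(ArCH2)-4-[(benzyloxy)methoxy]oxolane-3-carboxylate | COC(=O)[C@@H]1[C@@H](c2ccc(OCc3ccccc3)c(OC)c2)OC[C@]1(OCOCc2ccccc2)Cc2ccc(OCc3ccccc3)c(OC)c2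
F4 | step 4 | (2S,5R)-2-Ar-5-(ArCH2)-5-hydroperoxyoxan-4-one | O=C1[C@@](OO)(Cc2ccc(OCc3ccccc3)c(OC)c2)CO[C@H](c2ccc(OCc3ccccc3)c(OC)c2)C1
F5 | step 6 | (1E,4R)-1-Ar-4-(ArCH2)-4-[(benzyloxy)methoxy]-5-(triethylsilyloxy)pent-1-en-3-one | O=C(/C=C/c1ccc(OCc2ccccc2)c(OC)c1)[C@@](OCOCc1ccccc1)(Cc1ccc(OCc2ccccc2)c(OC)c1)CO[Si](CC)(CC)CC
F6 | step 6 | (1S,2R,4R)-1,2-epoxy derivative of F5 (trans-epoxide) | O=C([C@@H]1O[C@H]1c2ccc(OCc3ccccc3)c(OC)c2)[C@@](OCOCc1ccccc1)(Cc1ccc(OCc2ccccc2)c(OC)c1)CO[Si](CC)(CC)CC
F7 | step 6 | (1S,2R,4R)-1,2-epoxy-5-hydroxy ketone from F6 | O=C([C@@H]1O[C@H]1c2ccc(OCc3ccccc3)c(OC)c2)[C@@](OCOCc1ccccc1)(Cc1ccc(OCc2ccccc2)c(OC)c1)CO
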